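**Retrosynthetic overview**
1. Target 21 ⇒ C3–CH2CO2H bond (silyl ketene acetal + C-3 peroxycarbenium ion of 18) and C6–C1′ bond (side-chain alkylzinc 16 + C-6 peroxycarbenium ion of bis-peroxyketal 15, a new coupling). Both groups enter axially on the 4-ethyl-1,2-dioxane, so C-4 controls C-6 and then C-3.
2. 15 (the only ring of the target) ⇒ aerobic radical ring expansion of cyclobutanol 13, with O2 inserted into the C1–C2 bond.
3. 13 ⇒ 3-ethylcyclobutanone 8 by enantioselective deprotonation (sets C-4), Rubottom oxidation and EtMgBr addition.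
4. Side-chain iodide 7 ⇒ hex-1-ene 1 by two zirconium-catalysed asymmetric carboaluminations (C-4′, then C-2′).
5. Ring order: the cyclobutane is bought, the 1,2-dioxane is made from it in step 7 and is not opened again.

Assumption: 3-ethylcyclobutan-1-one and both antipodes of bis(1-neomenthylindenyl)zirconium dichloride are bought; dioxane positions are numbered as in the target (O-1, O-2, C-3 to C-6) in every name.

**Step 1**
Reactants: 1 hex-1-ene; 2 bromoethene
Product: 4 (4S)-4-methyloct-1-ene, via alkyldimethylalane 3 (not isolated)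
Conditions: Me3Al, (+)-bis(1-neomenthylindenyl)zirconium dichloride (4 mol%), (MeAlO)n (cat.), CH2Cl2, 23 °C; evaporate; then 2, Zn(OTf)2, Pd(DPEphos)Cl2 (3 mol%), i-Bu2AlH (6 mol%), DMF, 60 °C
Reagents that add atoms: trimethylaluminium, C[Al](C)C
Why: Zirconium-catalysed asymmetric carboalumination (ZACA reaction) delivers methyl to one alkene face (expected about 75–80% ee, S), and the primary alane 3 is vinylated in the same flask by Pd/Zn-cocatalysed Negishi cross-coupling without touching the new stereocentre.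

**Step 2**
Reactants: 4 (4S)-4-methyloct-1-ene
Product: 6 (2S,4S)-2-ethyl-4-methyloctan-1-ol, via alkyldiethylalane 5 (not isolated)
Conditions: Et3Al, (+)-bis(1-neomenthylindenyl)zirconium dichloride (5 mol%), (i-BuAlO)n (cat.), CH2Cl2, 0 → 23 °C; then O2, 0 °C; aq. NaOH; SiO2 chromatography
Reagents that add atoms: triethylaluminium, CC[Al](CC)CC; dioxygen, O=O
Why: A second ZACA reaction (same catalyst antipode, same facial sense, about 90% ee per event) sets C-2 under catalyst control, the C–Al bond is oxidised with retention, and removal of the minor diastereomer should leave the S,S alcohol in >98% ee by statistical amplification.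

**Step 3**
Reactants: 6 (2S,4S)-2-ethyl-4-methyloctan-1-ol
Product: 7 (2S,4S)-2-ethyl-1-iodo-4-methyloctane
Conditions: I2, PPh3, imidazole, CH2Cl2, 0 → 23 °C
Reagents that add atoms: iodine, II
Why: Appel-type iodination of a primary alcohol, with no stereocentre involved.

**Step 4**
Reactants: 8 3-ethylcyclobutan-1-one
Product: 10 {[(3S)-3-ethylcyclobut-1-en-1-yl]oxy}trimethylsilane, via lithium enolate 9 (not isolated)
Conditions: lithium (R,R)-bis(1-phenylethyl)amide (from the amine and n-BuLi), Me3SiCl (internal quench), THF, −100 °C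
Reagents that add atoms: chlorotrimethylsilane, C[Si](C)(C)Cl
Why: Enantioselective deprotonation of a prochiral ketone by a chiral lithium amide removes one of the two enantiotopic α-CH2 protons and makes C-3 (the later C-4) stereogenic, expected about 85–90% ee; the sense is assigned by analogy with 4-substituted cyclohexanones, the (S,S)-base is used if the first run shows the antipode, and the minor enantiomer is removed as a diastereomer after step 8.

**Step 5**
Reactants: 10 {[(3S)-3-ethylcyclobut-1-en-1-yl]oxy}trimethylsilane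
Product: 12 (2R,3S)-3-ethyl-2-(trimethylsilyloxy)cyclobutan-1-one, via silyloxy epoxide 11 (not isolated)
Conditions: dimethyldioxirane (1.05 equiv), acetone/CH2Cl2, −78 → 0 °C
Reagents that add atoms: dimethyldioxirane, CC1(C)OO1
Why: Rubottom oxidation: epoxidation anti to the ethyl group, then ring opening with 1,4-silyl shift; the neutral dioxirane avoids Baeyer–Villiger oxidation of the cyclobutanone, and the C-2 configuration is of no consequence later.

**Step 6**
Reactants: 12 (2R,3S)-3-ethyl-2-(trimethylsilyloxy)cyclobutan-1-one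
Product: 13 (2R,3S)-1,3-diethyl-2-(trimethylsilyloxy)cyclobutan-1-ol
Conditions: EtMgBr, Et2O, −78 °C; aq. NH4Cl
Reagents that add atoms: ethylmagnesium bromide, CC[Mg]Br
Why: Grignard 1,2-addition to the strained ketone; the carbinol is formed as a C-1 epimer mixture, which does not matter because C-1 becomes the ketal carbon C-6.

**Step 7**
Reactants: 13 (2R,3S)-1,3-diethyl-2-(trimethylsilyloxy)cyclobutan-1-ol
Product: 15 (4S)-4,6-diethyl-3,6-dimethoxy-1,2-dioxane, via hemiperketal 14 (not isolated)
Conditions: Co(acac)2 (20 mol%), O2 (1 atm), ClCH2CH2Cl, 25 °C; then MeOH, pyridinium p-toluenesulfonate (cat.), 3 Å sieves, 0 → 25 °C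
Reagents that add atoms: dioxygen, O=O; methanol, CO
Why: Cobalt-catalysed aerobic oxidative ring expansion of a cyclobutanol (radical, not pericyclic): the trivalent cobalt alkoxide gives an alkoxy radical, strain-driven β-scission breaks C1–C2 on the side that leaves the α-silyloxy radical, O2 capture and closure of the hydroperoxide onto the new ethyl ketone give 14, and acid methanolysis exchanges both anomeric groups for OMe while C-4 is untouched.

**Step 8**
Reactants: 15 (4S)-4,6-diethyl-3,6-dimethoxy-1,2-dioxane; 7 (2S,4S)-2-ethyl-1-iodo-4-methyloctane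
Product: 18 (4S,6S)-4,6-diethyl-6-[(2S,4S)-2-ethyl-4-methyloctyl]-3-methoxy-1,2-dioxane, via alkylzinc iodide 16 (not isolated), via peroxycarbenium triflate 17 (not isolated)
Conditions: 7, Zn dust (activated with Me3SiCl and BrCH2CH2Br), THF, 40 °C; then 15, Me3SiOTf (1.1 equiv), CH2Cl2, −78 → −40 °C
Reagents that add atoms: none
Why: Proposed new method: Me3SiOTf ionises the tertiary peroxyketal (faster than the secondary peroxyacetal at C-3) to the 6-ethyl-1,2-dioxan-6-ylium ion 17, whose half-chair keeps the C-4 ethyl pseudo-equatorial, and the primary alkylzinc iodide 16 (too weak a reductant to cleave the O–O bond at −78 °C) transfers its alkyl group along the axial trajectory, 1,3-trans to the C-4 ethyl, so the C6–C1′ bond and the quaternary centre form as 6S; the closest known reaction types are Lewis-acid-mediated additions of allylsilanes and silyl enol ethers to peroxycarbenium ions and alkylzinc additions to cyclic oxocarbenium ions (C-glycoside synthesis), whereas an sp3 organozinc has not been added to a peroxycarbenium ion.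

**Step 9**
Reactants: 18 (4S,6S)-4,6-diethyl-6-[(2S,4S)-2-ethyl-4-methyloctyl]-3-methoxy-1,2-dioxane
Product: 21 2-[(3S,4S,6S)-4,6-diethyl-6-[(2S,4S)-2-ethyl-4-methyloctyl]-1,2-dioxan-3-yl]acetic acid, via peroxycarbenium triflate 19 (not isolated), via trimethylsilyl ester 20 (not isolated)
Conditions: CH2=C(OSiMe3)2 (2 equiv), Me3SiOTf (1.0 equiv), CH2Cl2, −78 → −40 °C; aq. NaH2PO4
Reagents that add atoms: 1,1-bis(trimethylsilyloxy)ethene, C=C(O[Si](C)(C)C)O[Si](C)(C)C
Why: Mukaiyama-type addition of a silyl ketene acetal to a peroxycarbenium ion: in 19 the ring is locked with the C-6 side chain axial and both ethyl groups equatorial (the flipped form would put the two ethyl groups 1,3-diaxial), so axial attack at C-3 places the acetate arm cis to the C-4 ethyl (3S), and the silyl ester is hydrolysed on work-up.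

**Compound list**
1 | hex-1-ene | C=CCCCC | starting material
2 | bromoethene | C=CBr | starting material
3 | dimethyl[(2S)-2-methylhexyl]alane | CCCC[C@H](C)C[Al](C)C | intermediate
4 | (4S)-4-methyloct-1-ene | CCCC[C@H](C)CC=C | intermediate
5 | diethyl[(2S,4S)-2-ethyl-4-methyloctyl]alane | CCCC[C@H](C)C[C@H](CC)C[Al](CC)CC | intermediate
6 | (2S,4S)-2-ethyl-4-methyloctan-1-ol | CCCC[C@H](C)C[C@H](CC)CO | intermediate
7 | (2S,4S)-2-ethyl-1-iodo-4-methyloctane | CCCC[C@H](C)C[C@H](CC)CI | intermediate
8 | 3-ethylcyclobutan-1-one | CCC1CC(=O)C1 | starting material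
9 | lithium (3S)-3-ethylcyclobut-1-en-1-olate | [Li]OC1=C[C@@H](CC)C1 | intermediate
10 | {[(3S)-3-ethylcyclobut-1-en-1-yl]oxy}trimethylsilane | C[Si](C)(C)OC1=C[C@@H](CC)C1 | intermediate
11 | (3S)-3-ethyl-1-(trimethylsilyloxy)-5-oxabicyclo[2.1.0]pentane (epoxide anti to ethyl) | CC[C@H]1C[C@]2(O[Si](C)(C)C)O[C@H]12 | intermediate
12 | (2R,3S)-3-ethyl-2-(trimethylsilyloxy)cyclobutan-1-one | CC[C@H]1CC(=O)[C@@H]1O[Si](C)(C)C | intermediate
13 | (2R,3S)-1,3-diethyl-2-(trimethylsilyloxy)cyclobutan-1-ol (C-1 epimers) | CC[C@H]1CC(O)(CC)[C@@H]1O[Si](C)(C)C | intermediate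
14 | (4S)-4,6-diethyl-3-(trimethylsilyloxy)-1,2-dioxan-6-ol (C-3/C-6 epimers) | CCC1(O)C[C@H](CC)C(O[Si](C)(C)C)OO1 | intermediate
15 | (4S)-4,6-diethyl-3,6-dimethoxy-1,2-dioxane (C-3/C-6 epimers) | CCC1(OC)C[C@H](CC)C(OC)OO1 | intermediate
16 | [(2S,4S)-2-ethyl-4-methyloctyl]zinc iodide | CCCC[C@H](C)C[C@H](CC)C[Zn]I | intermediate
17 | (4S)-4,6-diethyl-3-methoxy-1,2-dioxan-6-ylium trifluoromethanesulfonate | CCC1=[O+]OC(OC)[C@@H](CC)C1.[O-]S(=O)(=O)C(F)(F)F | intermediate
18 | (4S,6S)-4,6-diethyl-6-[(2S,4S)-2-ethyl-4-methyloctyl]-3-methoxy-1,2-dioxane (C-3 epimers) | CCCC[C@H](C)C[C@H](CC)C[C@@]1(CC)C[C@H](CC)C(OC)OO1 | intermediate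
19 | (4S,6S)-4,6-diethyl-6-[(2S,4S)-2-ethyl-4-methyloctyl]-1,2-dioxan-3-ylium trifluoromethanesulfonate | CCCC[C@H](C)C[C@H](CC)C[C@@]1(CC)C[C@H](CC)C=[O+]O1.[O-]S(=O)(=O)C(F)(F)F | intermediate
20 | trimethylsilyl 2-[(3S,4S,6S)-4,6-diethyl-6-[(2S,4S)-2-ethyl-4-methyloctyl]-1,2-dioxan-3-yl]acetate | CCCC[C@H](C)C[C@H](CC)C[C@@]1(CC)C[C@H](CC)[C@H](CC(=O)O[Si](C)(C)C)OO1 | intermediate
21 | 2-[(3S,4S,6S)-4,6-diethyl-6-[(2S,4S)-2-ethyl-4-methyloctyl]-1,2-dioxan-3-yl]acetic acid | CCCC[C@H](C)C[C@H](CC)C[C@@]1(CC)C[C@H](CC)[C@H](CC(=O)O)OO1 | target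

**Step count**
Total steps: 9. Longest linear sequence: 6 (8 → 10 → 12 → 13 → 15 → 18 → 21).

**Three steps most likely to fail**

Step 8 (the proposed new coupling). The zinc reagent may not add to the peroxycarbenium ion, or the ion may fragment first. The fallback uses known chemistry, sets out from 4 and 15 and returns at 18. Wacker oxidation of 4 (PdCl2, CuCl, O2, DMF/H2O) gives (4S)-4-methyloctan-2-one F1. Kinetic enolisation (i-Pr2NLi, Me3SiCl, THF, −78 °C) gives trimethyl{[(4S)-4-methyloct-1-en-2-yl]oxy}silane F2. Me3SiOTf-mediated addition of F2 to the peroxycarbenium ion from 15 (the established silyl enol ether coupling, same axial approach) gives (4S)-1-[(4S,6R)-4,6-diethyl-3-methoxy-1,2-dioxan-6-yl]-4-methyloctan-2-one F3. Wittig ethylidenation (Ph3P=CHCH3, THF, −78 → 0 °C) gives (4S,6R)-4,6-diethyl-6-[(4S)-2-ethylidene-4-methyloctyl]-3-methoxy-1,2-dioxane F4. Diimide reduction (potassium azodicarboxylate, AcOH) then gives 18 together with its C-2′ epimer, which is separated by HPLC. This costs three more steps and a separation; the C6 descriptor changes to R in F3 and F4 only because the priorities change.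

Step 7 (ring expansion of an α-silyloxy cyclobutanol). The substrate class is untested under the cobalt/O2 conditions. The fallback sets out from 13 and returns at 15. K2CO3 in MeOH removes the silyl group to give (2R,3S)-1,3-diethylcyclobutane-1,2-diol F5. NaIO4 (THF/H2O, 0 °C) cleaves the glycol to (2S)-2-ethyl-4-oxohexanal F6, which is used at once to limit epimerisation. Ethereal H2O2 closes it to (4S)-4,6-diethyl-1,2-dioxane-3,6-diol F7, and MeOH with pyridinium p-toluenesulfonate gives 15.

Step 9 (C-3 substitution giving the free acid). The secondary peroxyacetal may ionise sluggishly, the bis-silyl acetal may react poorly, and 3,4-cis selectivity next to the ethyl group is the least secure stereochemical call. The fallback sets out from 18 and returns at 21. Allyltrimethylsilane with Me3SiOTf (CH2Cl2, −78 °C), the best-behaved axial nucleophile for peroxycarbenium ions, gives (3S,4S,6S)-4,6-diethyl-6-[(2S,4S)-2-ethyl-4-methyloctyl]-3-(prop-2-en-1-yl)-1,2-dioxane F8. Ozonolysis (O3, CH2Cl2, −78 °C; Me2S) gives 2-[(3S,4S,6S)-4,6-diethyl-6-[(2S,4S)-2-ethyl-4-methyloctyl]-1,2-dioxan-3-yl]acetaldehyde F9. Pinnick oxidation (NaClO2, NaH2PO4, 2-methylbut-2-ene) gives 21, and the C-3 epimers can be separated at the neutral stage F8.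

**Further compounds**
F1 | step 8 | (4S)-4-methyloctan-2-one | CCCC[C@H](C)CC(C)=O
F2 | step 8 | trimethyl{[(4S)-4-methyloct-1-en-2-yl]oxy}silane | CCCC[C@H](C)CC(=C)O[Si](C)(C)C
F3 | step 8 | (4S)-1-[(4S,6R)-4,6-diethyl-3-methoxy-1,2-dioxan-6-yl]-4-methyloctan-2-one | CCCC[C@H](C)CC(=O)C[C@@]1(CC)C[C@H](CC)C(OC)OO1
F4 | step 8 | (4S,6R)-4,6-diethyl-6-[(4S)-2-ethylidene-4-methyloctyl]-3-methoxy-1,2-dioxane | CCCC[C@H](C)CC(=CC)C[C@@]1(CC)C[C@H](CC)C(OC)OO1
F5 | step 7 | (2R,3S)-1,3-diethylcyclobutane-1,2-diol | CC[C@H]1CC(O)(CC)[C@@H]1O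
F6 | step 7 | (2S)-2-ethyl-4-oxohexanal | CCC(=O)C[C@H](CC)C=O
F7 | step 7 | (4S)-4,6-diethyl-1,2-dioxane-3,6-diol | CCC1(O)C[C@H](CC)C(O)OO1
F8 | step 9 | (3S,4S,6S)-4,6-diethyl-6-[(2S,4S)-2-ethyl-4-methyloctyl]-3-(prop-2-en-1-yl)-1,2-dioxane | CCCC[C@H](C)C[C@H](CC)C[C@@]1(CC)C[C@H](CC)[C@H](CC=C)OO1
F9 | step 9 | 2-[(3S,4S,6S)-4,6-diethyl-6-[(2S,4S)-2-ethyl-4-methyloctyl]-1,2-dioxan-3-yl]acetaldehyde | CCCC[C@H](C)C[C@H](CC)C[C@@]1(CC)C[C@H](CC)[C@H](CC=O)OO1
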